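The south run, charged with 0.65 M of substrate, had been read up to 40.0 h, and that same flask was now asked about at 8.0 d.

- south: substrate 0.65 M; the very flask that is asked about, followed so far
- flask: substrate 0.65 M; time 8.0 d

south run (percent of the substrate charged)

| time / h | substrate / % | product / % |
|---|---|---|
| 6.00 | 5.0 | 64.1 |
| 12.0 | 2.4 | 76.6 |
| 20.0 | 2.4 | 76.4 |
| 25.0 | 2.3 | 76.6 |
| 30.0 | 1.0 | 76.5 |
| 40.0 | 2.8 | 77.7 |

(standard deviation of a reading: 1 percentage point)

- what may be going on: substrate <-> intermediate; intermediate <-> product
- the reaction counts as stopped when no species that holds the substrate changes by six tenths of a point or more over the second half of the time

- which holds at 8.0 d: what has brought the reaction to rest, or that it has not come to rest (all of the substrate has reacted / forward and back rates have come level / it is still moving)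
- part of the substrate gone at 8.0 d
- the product standing at 8.0 d, as a percentage of the substrate charged
- the intermediate standing at 8.0 d, as a percentage of the substrate charged

1. I began with the main step by itself: substrate going forward, nothing returning. That picture put 100% of the charge past the substrate. But the south readings from 12.0 h on stayed flat, and their 5 substrate values averaged 2.18%.

2. I then added the way back. A substrate that stands flat above zero reads as forward and back rates level, so the conversion I read for the south flask came down to 97.8%.

3. Last I added the intermediate, with its own two-way step. The same 5 product readings averaged 76.8%, which left 21.1% unaccounted for. I called this the resting gap: the share of the charge that the flat readings of substrate and product do not show, read as the intermediate in the equilibrium mixture. Each reading behind it carries a scatter of 1 percentage point.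

4. I froze these shares. The product moved 1.1 points between 12.0 h and 40.0 h, against that scatter, so I carried them to 8.0 d unchanged.

The forecast called the flat stretch “a true plateau rather than a slowdown” and gave: forward and back rates have come level, conversion 97.8%, product 76.8%, intermediate 21%.

At 8.0 d the flask gave: forward and back rates have come level, conversion 97.8%, product 77.0%, intermediate 20.8%.

    substrate ⇌ intermediate (K = 9.60, k = 0.700 h⁻¹)
    intermediate ⇌ product (K = 3.70, k = 0.380 h⁻¹)

In the south flask the substrate went first, with a forward half-life of 0.99 h, short against 8.0 d, and at 0.0417 d intermediate was made 2.29 times as fast as it was used up, each step taken net. The step from intermediate to product had >99.9% of its turnover up to 8.0 d behind it by 1.60 d, and from 0.800 d to 80.0 d the intermediate in that flask stood at 20.8%. The resting gap of 21.1% lay 0.30 points from the intermediate in that flask. Applied to the neighbour charged with 0.26 M of substrate, the gap gave 0.0549 M of intermediate, and at 8.00 d that neighbour held 20.8% of its charge as intermediate, which is 0.0541 M.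

The runs were computed with constants of no real substance.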